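**Plan**
1. Cuts (prostanoid locants; the ring is C8–C12, C9 the ketone, C10 the C–Cl carbon, C12 the quaternary carbinol carbon): first the 12-acetate, then C6–C7 (sp2–sp2 coupling of a C7 enol triflate with a (Z)-alkenylboronate carrying C1–C6), then C10=C11 and C9–C8 together, which removes a chloroketene-type C2 unit (C9–C10) from the ring.
2. What remains is a 2-silyloxy-2-octenylsuccinaldehyde (C7–C8–C12–C11). The enabling feature is that quaternary ring carbon C12 lies between C11 and C8: the C11 formyl group has no α-hydrogen, so only C7/C8 can form an enamine, which makes C8 the single nucleophile (for acyl carbon C9) and C11 the single electrophile (for carbanion C10).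
3. Forward: (S)-malic acid → dioxolanone → alkylation with 1-bromooct-2-yne (quaternary C12) → Lindlar reduction → triol → dialdehyde. The cyclopentenone, the only ring, then arises in one operation by enamine acylation and intramolecular Horner–Wadsworth–Emmons closure with 2-chloro-2-(diethoxyphosphoryl)acetyl chloride.
4. The upper chain is joined last at C7 by Suzuki–Miyaura coupling, followed by desilylation and acetylation.
5. Stereochemistry: C12 comes from (S)-malic acid by self-regeneration of the stereocentre (alkylation anti to tert-butyl, net retention); 14Z from Lindlar reduction; 5Z from trans-hydroboration; 7E from the (E)-enol triflate; both alkene geometries are retained in the coupling.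
6. The helpers (tert-butyl acetal, morpholine, diethoxyphosphoryl, triethylsilyl) are all removed again, two of them inside the key step.

Key step: step 9

Remark: 14 and 15 are drawn as single alkene isomers and 15, F6 and F7 without configuration at carbons that later become sp2; any isomer should lead to the same product.

Step 1
Reactants: 1 (S)-malic acid; 2 pivalaldehyde
Product: 3 [(2S,4S)-2-tert-butyl-5-oxo-1,3-dioxolan-4-yl]acetic acid (cis)
Conditions: TsOH·H2O (cat.), H2SO4 (cat.), pentane, reflux, Dean–Stark; recrystallisation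
Reagents that add atoms: none
Why: Acid-catalysed acetalisation of the α-hydroxy acid unit should give the five-membered dioxolanone, in which the thermodynamically preferred cis isomer (purified by crystallisation) stores the malic acid configuration in a new acetal centre.

Step 2
Reactants: 3 [(2S,4S)-2-tert-butyl-5-oxo-1,3-dioxolan-4-yl]acetic acid; 4 1-bromooct-2-yne
Product: 5 [(2S,4S)-2-tert-butyl-4-(oct-2-yn-1-yl)-5-oxo-1,3-dioxolan-4-yl]acetic acid
Conditions: LiHMDS (2.1 equiv), THF, −78 °C; then 4, −78 → −40 °C; aq. HCl work-up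
Reagents that add atoms: none
Why: Dioxolanone enolate alkylation (self-regeneration of the stereocentre): the carboxylate/lactone-enolate dianion is alkylated by the propargylic bromide on the face anti to tert-butyl, which should set the quaternary C12 centre with net retention.

Step 3
Reactants: 5 [(2S,4S)-2-tert-butyl-4-(oct-2-yn-1-yl)-5-oxo-1,3-dioxolan-4-yl]acetic acid
Product: 6 [(2S,4S)-2-tert-butyl-4-[(2Z)-oct-2-en-1-yl]-5-oxo-1,3-dioxolan-4-yl]acetic acid
Conditions: H2 (1 atm), Lindlar catalyst (Pd/CaCO3 poisoned with Pb(OAc)2), quinoline, EtOAc, rt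
Reagents that add atoms: none
Why: Lindlar semi-hydrogenation adds H2 syn to the isolated alkyne and should give the 14Z alkene before any other reducible π-system is present.

Step 4
Reactants: 6 [(2S,4S)-2-tert-butyl-4-[(2Z)-oct-2-en-1-yl]-5-oxo-1,3-dioxolan-4-yl]acetic acid
Product: 7 (2S)-2-[(2Z)-oct-2-en-1-yl]butane-1,2,4-triol
Conditions: LiAlH4, THF, 0 °C → rt; aqueous NaOH work-up
Reagents that add atoms: none
Why: Hydride reduction of the carboxylic acid and of the lactone carbonyl (with collapse of the acetal) should release the triol without touching the isolated Z alkene or the quaternary centre.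

Step 5
Reactants: 7 (2S)-2-[(2Z)-oct-2-en-1-yl]butane-1,2,4-triol
Product: 8 (2S)-2-[(2Z)-oct-2-en-1-yl]-1,2,4-tris(triethylsilyloxy)butane
Conditions: TESOTf (3.5 equiv), 2,6-lutidine, CH2Cl2, −78 → 0 °C
Reagents that add atoms: triethylsilyl trifluoromethanesulfonate, CC[Si](CC)(CC)OS(=O)(=O)C(F)(F)F
Why: The silyl triflate is reactive enough to silylate the tertiary alcohol as well as both primary ones, giving one uniform protecting group.

Step 6
Reactants: 8 (2S)-2-[(2Z)-oct-2-en-1-yl]-1,2,4-tris(triethylsilyloxy)butane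
Product: 9 (2S)-2-[(2Z)-oct-2-en-1-yl]-2-(triethylsilyloxy)butanedial
Conditions: (COCl)2, DMSO, CH2Cl2, −78 → −35 °C; then Et3N, −78 → 0 °C
Reagents that add atoms: none
Why: Under Swern conditions unhindered primary triethylsilyl ethers are cleaved at oxygen and oxidised in the same flask while the tertiary silyl ether is inert, so both chain ends should become aldehydes in one operation.

Step 7
Reactants: 10 triethyl 2-chloro-2-phosphonoacetate
Product: 11 2-chloro-2-(diethoxyphosphoryl)acetic acid
Conditions: NaOH (1.05 equiv), EtOH–H2O, 0 °C → rt; then aq. HCl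
Reagents that add atoms: sodium hydroxide, [Na+].[OH-]
Why: Saponification should hydrolyse the carboxylic ester selectively, since phosphonate diesters are much slower to hydrolyse under these conditions.

Step 8
Reactants: 11 2-chloro-2-(diethoxyphosphoryl)acetic acid
Product: 12 2-chloro-2-(diethoxyphosphoryl)acetyl chloride
Conditions: (COCl)2, DMF (cat.), CH2Cl2, 0 °C → rt; used crude
Reagents that add atoms: oxalyl chloride, ClC(=O)C(Cl)=O
Why: Standard acid chloride formation through the Vilsmeier-type chloroiminium catalyst gives the acylating form of the C2 unit.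

Step 9
Reactants: 9 (2S)-2-[(2Z)-oct-2-en-1-yl]-2-(triethylsilyloxy)butanedial; 13 morpholine; 12 2-chloro-2-(diethoxyphosphoryl)acetyl chloride
Product: 17 (4R,5Z)-2-chloro-5-(hydroxymethylidene)-4-[(2Z)-oct-2-en-1-yl]-4-(triethylsilyloxy)cyclopent-2-en-1-one, via morpholine enamine 14 (not isolated), via acylated enaminone phosphonate 15 (not isolated), via morpholinomethylidene cyclopentenone 16 (not isolated)
Conditions: 13 (1.0 equiv), 4 Å MS, CH2Cl2, 0 °C; Et3N, then 12, −40 → 0 °C; DBU, 0 °C → rt; then 0.5 M HCl, THF, 0 °C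
Reagents that add atoms: water, O
Why: Morpholine condenses only at the C7 aldehyde (the C11 aldehyde on quaternary C12 has no α-hydrogen), and the enamine β-carbon C8 is C-acylated by acid chloride 12 (Stork enamine acylation), which forms C9–C8 and leaves a vinylogous amide without an acidic C8–H. DBU then deprotonates C10 (flanked by phosphoryl, chlorine and the C9 carbonyl), the carbanion adds to the C11 aldehyde, syn-elimination of diethyl phosphate forms C10=C11 (intramolecular Horner–Wadsworth–Emmons reaction), and dilute acid hydrolyses the vinylogous amide to the hydroxymethylidene ketone. The closest known reaction types are the acylation of aldehyde enamines with acid chlorides and the Horner–Wadsworth–Emmons cyclopentenone annulation of keto phosphonate aldehydes, which together amount to a formal (3+2) addition of a chloroketene across the C8/C11 donor–acceptor pair. The five-membered ring closes by 5-exo-trig attack of C10 on the C11 carbonyl. No stereocentre is created, because C10 becomes sp2, and C12 is quaternary and cannot epimerise. The step needs chemoselection between the two aldehydes, C- over N-acylation, and olefination over Darzens closure; the quaternary C12 secures the first, the reversibility of enamine N-acylation the second, and the phosphoryl group (fast oxaphosphetane collapse) the third.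

Step 10
Reactants: 17 (4R,5Z)-2-chloro-5-(hydroxymethylidene)-4-[(2Z)-oct-2-en-1-yl]-4-(triethylsilyloxy)cyclopent-2-en-1-one
Product: 18 [(E)-[(2R)-4-chloro-2-[(2Z)-oct-2-en-1-yl]-5-oxo-2-(triethylsilyloxy)cyclopent-3-en-1-ylidene]methyl] trifluoromethanesulfonate
Conditions: PhNTf2, i-Pr2NEt, CH2Cl2, 0 °C → rt; used without storage
Reagents that add atoms: N-phenylbis(trifluoromethanesulfonimide), FC(F)(F)S(=O)(=O)N(c1ccccc1)S(=O)(=O)C(F)(F)F
Why: O-Sulfonylation of the vinylogous acid at the unhindered formyl-derived oxygen; with a non-coordinating ammonium counter-ion the enolate should react in its extended form, placing the triflate anti to the C9 carbonyl (E), which is the geometry needed for 7E.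

Step 11
Reactants: 19 methyl hex-5-ynoate; 20 pinacolborane
Product: 21 methyl (5Z)-6-(4,4,5,5-tetramethyl-1,3,2-dioxaborolan-2-yl)hex-5-enoate
Conditions: [RhCl(cod)]2 (1.5 mol %), P(i-Pr)3 (6 mol %), Et3N, cyclohexane, rt
Reagents that add atoms: none
Why: Rhodium-catalysed trans-hydroboration of a terminal alkyne proceeds through a rhodium vinylidene and delivers boron and hydrogen anti, which should give the (Z)-alkenylboronate and so set 5Z.

Step 12
Reactants: 18 [(E)-[(2R)-4-chloro-2-[(2Z)-oct-2-en-1-yl]-5-oxo-2-(triethylsilyloxy)cyclopent-3-en-1-ylidene]methyl] trifluoromethanesulfonate; 21 methyl (5Z)-6-(4,4,5,5-tetramethyl-1,3,2-dioxaborolan-2-yl)hex-5-enoate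
Product: 22 methyl (5Z,7E)-7-[(2R)-4-chloro-2-[(2Z)-oct-2-en-1-yl]-5-oxo-2-(triethylsilyloxy)cyclopent-3-en-1-ylidene]hept-5-enoate
Conditions: PdCl2(dppf) (5 mol %), K3PO4 (3 M aq.), THF, 0 °C → rt
Reagents that add atoms: none
Why: Suzuki–Miyaura coupling proceeds with retention at both sp2 carbons, so the 5Z,7E diene should result; zerovalent palladium inserts into the activated vinylogous triflate far faster than into the C10–Cl bond, and the tertiary silyl ether cannot ionise to an allyl complex.

Step 13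
Reactants: 22 methyl (5Z,7E)-7-[(2R)-4-chloro-2-[(2Z)-oct-2-en-1-yl]-5-oxo-2-(triethylsilyloxy)cyclopent-3-en-1-ylidene]hept-5-enoate
Product: 23 methyl (5Z,7E)-7-[(2R)-4-chloro-2-hydroxy-2-[(2Z)-oct-2-en-1-yl]-5-oxocyclopent-3-en-1-ylidene]hept-5-enoate
Conditions: HF·pyridine, pyridine, THF, 0 °C → rt
Reagents that add atoms: none
Why: Buffered fluoride-mediated desilylation should free the tertiary alcohol, whose ionisation is disfavoured because the resulting cation would be a destabilised, carbonyl-conjugated cyclopentadienyl-type cation.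

Step 14
Reactants: 23 methyl (5Z,7E)-7-[(2R)-4-chloro-2-hydroxy-2-[(2Z)-oct-2-en-1-yl]-5-oxocyclopent-3-en-1-ylidene]hept-5-enoate
Product: 24 methyl (5Z,7E)-7-[(2R)-2-acetoxy-4-chloro-2-[(2Z)-oct-2-en-1-yl]-5-oxocyclopent-3-en-1-ylidene]hept-5-enoate (target)
Conditions: Ac2O, DMAP, Et3N, CH2Cl2, rt
Reagents that add atoms: acetic anhydride, CC(=O)OC(C)=O
Why: DMAP-catalysed acylation through the N-acetylpyridinium ion is the standard way to esterify a hindered tertiary alcohol and leaves the configuration at C12 untouched, because the C–O bond is not broken.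

**Compound list**
1 | (S)-malic acid | OC(=O)C[C@H](O)C(O)=O | starting material
2 | pivalaldehyde (2,2-dimethylpropanal) | CC(C)(C)C=O | starting material
3 | [(2S,4S)-2-tert-butyl-5-oxo-1,3-dioxolan-4-yl]acetic acid | OC(=O)C[C@@H]1O[C@H](C(C)(C)C)OC1=O | intermediate
4 | 1-bromooct-2-yne | CCCCCC#CCBr | starting material
5 | [(2S,4S)-2-tert-butyl-4-(oct-2-yn-1-yl)-5-oxo-1,3-dioxolan-4-yl]acetic acid | OC(=O)C[C@]1(CC#CCCCCC)O[C@H](C(C)(C)C)OC1=O | intermediate
6 | [(2S,4S)-2-tert-butyl-4-[(2Z)-oct-2-en-1-yl]-5-oxo-1,3-dioxolan-4-yl]acetic acid | OC(=O)C[C@]1(C/C=C\CCCCC)O[C@H](C(C)(C)C)OC1=O | intermediate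
7 | (2S)-2-[(2Z)-oct-2-en-1-yl]butane-1,2,4-triol | CCCCC/C=C\C[C@@](CCO)(O)CO | intermediate
8 | (2S)-2-[(2Z)-oct-2-en-1-yl]-1,2,4-tris(triethylsilyloxy)butane | CCCCC/C=C\C[C@@](CCO[Si](CC)(CC)CC)(O[Si](CC)(CC)CC)CO[Si](CC)(CC)CC | intermediate
9 | (2S)-2-[(2Z)-oct-2-en-1-yl]-2-(triethylsilyloxy)butanedial | CCCCC/C=C\C[C@@](CC=O)(O[Si](CC)(CC)CC)C=O | intermediate
10 | triethyl 2-chloro-2-phosphonoacetate | CCOC(=O)C(Cl)P(=O)(OCC)OCC | starting material
11 | 2-chloro-2-(diethoxyphosphoryl)acetic acid | CCOP(=O)(OCC)C(Cl)C(O)=O | intermediate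
12 | 2-chloro-2-(diethoxyphosphoryl)acetyl chloride | CCOP(=O)(OCC)C(Cl)C(Cl)=O | intermediate
13 | morpholine | C1COCCN1 | starting material
14 | (2S,3E)-4-(morpholin-4-yl)-2-[(2Z)-oct-2-en-1-yl]-2-(triethylsilyloxy)but-3-enal | CCCCC/C=C\C[C@@](/C=C/N1CCOCC1)(O[Si](CC)(CC)CC)C=O | intermediate
15 | diethyl [(4S,6Z)-1-chloro-4-formyl-3-(morpholin-4-ylmethylidene)-2-oxo-4-(triethylsilyloxy)dodec-6-en-1-yl]phosphonate | CCCCC/C=C\C[C@@](/C(C(=O)C(Cl)P(=O)(OCC)OCC)=C\N1CCOCC1)(O[Si](CC)(CC)CC)C=O | intermediate
16 | (4R,5E)-2-chloro-5-(morpholin-4-ylmethylidene)-4-[(2Z)-oct-2-en-1-yl]-4-(triethylsilyloxy)cyclopent-2-en-1-one | CCCCC/C=C\C[C@@]1(O[Si](CC)(CC)CC)C=C(Cl)C(=O)/C1=C/N2CCOCC2 | intermediate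
17 | (4R,5Z)-2-chloro-5-(hydroxymethylidene)-4-[(2Z)-oct-2-en-1-yl]-4-(triethylsilyloxy)cyclopent-2-en-1-one | CCCCC/C=C\C[C@@]1(O[Si](CC)(CC)CC)C=C(Cl)C(=O)/C1=C\O | intermediate
18 | [(E)-[(2R)-4-chloro-2-[(2Z)-oct-2-en-1-yl]-5-oxo-2-(triethylsilyloxy)cyclopent-3-en-1-ylidene]methyl] trifluoromethanesulfonate | CCCCC/C=C\C[C@@]1(O[Si](CC)(CC)CC)C=C(Cl)C(=O)/C1=C/OS(=O)(=O)C(F)(F)F | intermediate
19 | methyl hex-5-ynoate | COC(=O)CCCC#C | starting material
20 | pinacolborane | CC1(C)OBOC1(C)C | starting material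
21 | methyl (5Z)-6-(4,4,5,5-tetramethyl-1,3,2-dioxaborolan-2-yl)hex-5-enoate | COC(=O)CCC/C=C\B1OC(C)(C)C(C)(C)O1 | intermediate
22 | methyl (5Z,7E)-7-[(2R)-4-chloro-2-[(2Z)-oct-2-en-1-yl]-5-oxo-2-(triethylsilyloxy)cyclopent-3-en-1-ylidene]hept-5-enoate | CCCCC/C=C\C[C@@]1(O[Si](CC)(CC)CC)C=C(Cl)C(=O)/C1=C/C=C\CCCC(=O)OC | intermediate
23 | methyl (5Z,7E)-7-[(2R)-4-chloro-2-hydroxy-2-[(2Z)-oct-2-en-1-yl]-5-oxocyclopent-3-en-1-ylidene]hept-5-enoate | CCCCC/C=C\C[C@@]1(O)C=C(Cl)C(=O)/C1=C/C=C\CCCC(=O)OC | intermediate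
24 | methyl (5Z,7E)-7-[(2R)-2-acetoxy-4-chloro-2-[(2Z)-oct-2-en-1-yl]-5-oxocyclopent-3-en-1-ylidene]hept-5-enoate | CCCCC/C=C\C[C@@]1(OC(C)=O)C=C(Cl)C(=O)/C1=C/C=C\CCCC(=O)OC | target

Total steps: 14. Longest linear sequence: 11 steps (steps 1–6, 9, 10, 12, 13, 14).

**Steps most likely to fail**

Step 9. The risks are β-elimination of the tertiary silyloxy group through the enamine, which would destroy the C12 centre, and sluggish C-acylation at the hindered C8. The fallback uses no amine, a different C2 unit and a different ring closure. It sets out from 9: TBSOTf and Et3N should convert the only enolisable aldehyde into silyl enol ether (2S,3Z)-4-(tert-butyldimethylsilyloxy)-2-[(2Z)-oct-2-en-1-yl]-2-(triethylsilyloxy)but-3-enal F1. C-Acylation of F1 with trichloroacetyl chloride should give the trichloromethyl keto aldehyde (2S,3Z)-5,5,5-trichloro-3-(hydroxymethylidene)-2-[(2Z)-oct-2-en-1-yl]-4-oxo-2-(triethylsilyloxy)pentanal F2. CrCl2 in THF should then effect a Reformatsky-type addition of the chromium enolate to the C11 aldehyde and reductive β-elimination to the α-chloro enone. This gives 17, where the route is rejoined.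

Step 10. The risks are poor control of O-regioselectivity or enol geometry in the sulfonylation and hydrolytic loss of the vinylogous triflate. The fallback makes C7=C8 by aldol condensation and so needs neither step 10 nor step 12. It sets out from 17: retro-Claisen deformylation (K2CO3, MeOH) should give (4S)-2-chloro-4-[(2Z)-oct-2-en-1-yl]-4-(triethylsilyloxy)cyclopent-2-en-1-one F3. In parallel, Wittig reaction of methyl 5-oxopentanoate with the ylide from (1,3-dioxolan-2-ylmethyl)triphenylphosphonium bromide should give methyl (5Z)-6-(1,3-dioxolan-2-yl)hex-5-enoate F4, and mild acid hydrolysis should give methyl (5Z)-7-oxohept-5-enoate F5. The lithium enolate of F3 (LDA, THF, −78 °C) should add to F5 to give the aldol methyl (5Z)-7-[(2S)-4-chloro-2-[(2Z)-oct-2-en-1-yl]-5-oxo-2-(triethylsilyloxy)cyclopent-3-en-1-yl]-7-hydroxyhept-5-enoate F6. Mesylation (MsCl, Et3N) to the methanesulfonate F7 and elimination with DBU should give the thermodynamically preferred 7E dienone 22, where the route is rejoined.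

Step 12. The risks are hydrolysis of the triflate by aqueous base before transmetalation, and protodeboronation or Z-to-E isomerisation of the alkenylboron partner. The fallback joins the chain as an alkyne and sets 5Z afterwards. It sets out from 18 and alkyne 19: Sonogashira coupling (PdCl2(PPh3)2, CuI, Et3N, THF) should give the dienyne methyl (7E)-7-[(2R)-4-chloro-2-[(2Z)-oct-2-en-1-yl]-5-oxo-2-(triethylsilyloxy)cyclopent-3-en-1-ylidene]hept-5-ynoate F8. Zn(Cu/Ag) in aqueous methanol should reduce only the conjugated triple bond, by syn addition, to the Z alkene. This gives 22, where the route is rejoined.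

**Further compounds**
F1 | step 9 | (2S,3Z)-4-(tert-butyldimethylsilyloxy)-2-[(2Z)-oct-2-en-1-yl]-2-(triethylsilyloxy)but-3-enal | CCCCC/C=C\C[C@@](/C=C\O[Si](C)(C)C(C)(C)C)(O[Si](CC)(CC)CC)C=O
F2 | step 9 | (2S,3Z)-5,5,5-trichloro-3-(hydroxymethylidene)-2-[(2Z)-oct-2-en-1-yl]-4-oxo-2-(triethylsilyloxy)pentanal | CCCCC/C=C\C[C@@](/C(=C/O)C(=O)C(Cl)(Cl)Cl)(O[Si](CC)(CC)CC)C=O
F3 | step 10 | (4S)-2-chloro-4-[(2Z)-oct-2-en-1-yl]-4-(triethylsilyloxy)cyclopent-2-en-1-one | CCCCC/C=C\C[C@@]1(O[Si](CC)(CC)CC)C=C(Cl)C(=O)C1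
F4 | step 10 | methyl (5Z)-6-(1,3-dioxolan-2-yl)hex-5-enoate | COC(=O)CCC/C=C\C1OCCO1
F5 | step 10 | methyl (5Z)-7-oxohept-5-enoate | COC(=O)CCC/C=C\C=O
F6 | step 10 | methyl (5Z)-7-[(2S)-4-chloro-2-[(2Z)-oct-2-en-1-yl]-5-oxo-2-(triethylsilyloxy)cyclopent-3-en-1-yl]-7-hydroxyhept-5-enoate | CCCCC/C=C\C[C@@]1(O[Si](CC)(CC)CC)C=C(Cl)C(=O)C1C(O)/C=C\CCCC(=O)OC
F7 | step 10 | methyl (5Z)-7-[(2S)-4-chloro-2-[(2Z)-oct-2-en-1-yl]-5-oxo-2-(triethylsilyloxy)cyclopent-3-en-1-yl]-7-(methylsulfonyloxy)hept-5-enoate | CCCCC/C=C\C[C@@]1(O[Si](CC)(CC)CC)C=C(Cl)C(=O)C1C(OS(C)(=O)=O)/C=C\CCCC(=O)OC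
F8 | step 12 | methyl (7E)-7-[(2R)-4-chloro-2-[(2Z)-oct-2-en-1-yl]-5-oxo-2-(triethylsilyloxy)cyclopent-3-en-1-ylidene]hept-5-ynoate | CCCCC/C=C\C[C@@]1(O[Si](CC)(CC)CC)C=C(Cl)C(=O)/C1=C/C#CCCCC(=O)OC
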